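**Plan (labdane numbering)**
Cuts: O–C15 of ring D (back to an ethynyl group on C13 and a C16 carbinol) and C8–OAc (back to a 7-enol acetate). C8 is then reconnected to C16, which turns ring C into a 7-oxanorbornane. That bicycle is cut at C8–C9 and C13–C16 together, and the monocyclic rest at C7–C8, C5–C6, the two C4–CH3 bonds, C9–C10 and C13–C14.
Enabling feature: ring C (O, C9, C11, C12, C13) is a tetrahydrofuran, that is a reduced 2,5-disubstituted furan. Its α-carbons C9 and C13 are both fully substituted and hold C8 and C16 on the same face, so a C8=C16 dienophile can bridge that face.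
Forward order: ring A comes from 3-methylcyclohexenone and receives the furan, the side arm and the gem-dimethyl group. Rings B and C form together in the cycloaddition, the auxiliary C8–C16 bond is then broken, and ring D closes last.
Stereochemistry: C10 from a copper-catalysed asymmetric conjugate addition, C5 from a palladium-catalysed asymmetric allylation, C9 and C13 from the cycloaddition (chair tether, exo side arm), C8 from α-face epoxidation of the enol acetate followed by an inverting acetoxy shift.

Key step: step 8

Assumption: the carbinol carbon C7 in 12 and 16 forms as an epimer mixture, is drawn without configuration, and is erased in the next operation.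

**Step 1**
Reactants: 1 2-bromofuran; 2 ethynyltriisopropylsilane
Product: 3 2-[(triisopropylsilyl)ethynyl]furan
Conditions: PdCl2(PPh3)2 (2 mol %), CuI (4 mol %), Et3N, THF, 40 °C
Reagents that add atoms: none
Why: Sonogashira coupling of a 2-halofuran with a terminal alkyne is routine and brings in C14–C15 as a slim, base-stable group that tempers the acid sensitivity of the furan and later closes ring D by isomerisation.

**Step 2**
Reactants: 3 2-[(triisopropylsilyl)ethynyl]furan; 4 3-methylcyclohex-2-en-1-one; 5 allyl chloroformate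
Product: 9 allyl (S)-3-methyl-3-{5-[(triisopropylsilyl)ethynyl]furan-2-yl}cyclohex-1-en-1-yl carbonate, via 5-lithiofuran 6 (not isolated), via furyldimethylaluminium 7 (not isolated), via aluminium enolate 8 (not isolated)
Conditions: n-BuLi, THF, −78 to 0 °C; Me2AlCl, −78 to 23 °C; 4, Cu(OTf)2 (5 mol %), chiral sulfonate-bearing imidazolinium salt (carbene precursor, 5 mol %), THF, −30 °C; 5, −30 to 0 °C
Reagents that add atoms: none
Why: The copper–carbene-catalysed asymmetric conjugate addition of a heteroaryl(dimethyl)aluminium reagent to a β-substituted cyclic enone transfers the furyl group in preference to methyl and sets quaternary C10 under ligand control (the ligand antipode giving S is used), and O-acylation of the aluminium enolate stores the C4=C5 enolate regiochemistry.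

**Step 3**
Reactants: 9 allyl enol carbonate
Product: 10 (2R,3S)-2-allyl-3-methyl-3-{5-[(triisopropylsilyl)ethynyl]furan-2-yl}cyclohexan-1-one
Conditions: Pd2(dba)3·CHCl3 (2.5 mol %), ANDEN-phenyl bis(diphenylphosphinobenzamide) ligand (5.5 mol %, enantiomer matched to 9), toluene, 23 °C
Reagents that add atoms: none
Why: The decarboxylative asymmetric allylic alkylation (Tsuji–Trost type) releases the enolate only at C5 under neutral conditions, and C–C bond formation anti to the furyl group, reinforced by the chiral ligand, places the side arm trans to the furan (H-5 α) without later epimerisation.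

**Step 4**
Reactants: 10 allyl ketone
Product: 11 2-[(1S,2S)-2-allyl-1,3,3-trimethylcyclohexyl]-5-[(triisopropylsilyl)ethynyl]furan
Conditions: Me2Zn, TiCl4 (gives Me2TiCl2, 3 equiv), CH2Cl2, −30 to 0 °C
Reagents that add atoms: dimethylzinc C[Zn]C (methyl source, acting as dichlorodimethyltitanium C[Ti](C)(Cl)Cl)
Why: Geminal dimethylation of a ketone with Me2TiCl2 proceeds by methyl addition, ionisation of the tertiary titanium alkoxide and a second methyl transfer; the reagent is non-basic, so C5 is kept, and the alkynyl-deactivated furan, the silyl alkyne and the terminal alkene should be spared at low temperature.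

**Step 5**
Reactants: 11 allyl compound
Product: 13 2-[(1S,2S)-2,6,6-trimethyl-2-{5-[(triisopropylsilyl)ethynyl]furan-2-yl}cyclohexyl]acetaldehyde, via vicinal diol 12 (not isolated)
Conditions: OsO4 (2 mol %), NaIO4, 2,6-lutidine, dioxane/H2O, 23 °C
Reagents that add atoms: osmium tetroxide O=[Os](=O)(=O)=O; sodium periodate [Na+].[O-]I(=O)(=O)=O
Why: Lemieux–Johnson cleavage takes the monosubstituted alkene much faster than the aromatic furan or the silyl alkyne, where ozone would not discriminate, and leaves the C6–C7 aldehyde.

**Step 6**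
Reactants: 13 aldehyde; 14 1-bromobut-2-yne
Product: 16 allenyl carbinol (7RS)-3-methyl-1-[ring A unit]penta-3,4-dien-2-ol, via but-2-ynylindium dibromide 15 (not isolated)
Conditions: In (powder), THF/H2O, 23 °C
Reagents that add atoms: none
Why: In the indium Barbier reaction a γ-substituted propargyl bromide reacts through its remote carbon (SE2'), so C7–C8 forms at the methyl-bearing carbon and the α-methyl allenyl carbinol is expected.

**Step 7**
Reactants: 16 allenyl carbinol
Product: 17 allenyl ketone 3-methyl-1-[(1S,2S)-2,6,6-trimethyl-2-{5-[(triisopropylsilyl)ethynyl]furan-2-yl}cyclohexyl]penta-3,4-dien-2-one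
Conditions: Dess–Martin periodinane, CH2Cl2, 0 °C
Reagents that add atoms: none
Why: Dess–Martin oxidation of α-allenic alcohols is mild enough to deliver the allenyl ketone without isomerisation and removes the C7 stereocentre.

**Step 8**
Reactants: 17 allenyl ketone
Product: 18 7-oxanorbornene adduct (rings A/B trans-fused, oxygen bridge 9α,13, C11=C12, exocyclic methylene on C16, C8 methyl β, C16 α on C8, silylethynyl on C13)
Conditions: Me2AlCl (1.1 equiv), CH2Cl2, −78 to −20 °C
Reagents that add atoms: none
Why: Me2AlCl binds the C7 carbonyl and lowers the LUMO of the conjugated C8=C16 bond of the allene, which adds across the furan termini C9 and C13 in a concerted, asynchronous [4+2] event with C8–C9 leading; the closest known reaction type is the Lewis-acid-promoted intramolecular Diels–Alder reaction of furans with allenyl ketones. Ring B closes as a six-membered carbocycle through the four-atom tether C10–C5–C6–C7 in a chair-like array, and ring C appears at the same time as the oxygen bridge of a 7-oxabicyclo[2.2.1]heptene completed by C13–C16. C9 is controlled by the tether, which can only lie exo (syn to the bridge); with the ring A bonds at C5 and C10 trans-diequatorial, the chair puts O axial (α) and C11 equatorial (β). C13 follows from C9 because the dienophile adds suprafacially to one furan face, so C8 and C16 sit on the same side of ring C, while C8 (methyl endo, β) follows from the exo tether and is erased in step 12. The step needs site selectivity for the proximal over the distal allene bond, secured by conjugation with the complexed ketone and by tether length, and it must not revert, which the release of cumulene strain, the low temperature and the slim sp carbons at C16 and C14 should ensure.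

**Step 9**
Reactants: 18 oxanorbornene adduct
Product: 19 11,12-dihydro adduct (7-oxanorbornane)
Conditions: 2-nitrobenzenesulfonylhydrazide, Et3N, CH2Cl2, 23 °C
Reagents that add atoms: none
Why: Diimide reduction is fastest for strained cis-disubstituted alkenes, so C11=C12 should be saturated while the methylene flanked by two quaternary carbons and the hindered silyl alkyne remain, and cycloreversion is shut off.

**Step 10**
Reactants: 19 dihydro adduct
Product: 20 7,16-diketone
Conditions: O3, pyridine, CH2Cl2, −78 °C
Reagents that add atoms: ozone [O-][O+]=O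
Why: Pyridine-mediated reductive ozonolysis cleaves the only remaining C=C directly to the ketone, removes the surplus allene carbon, and should outrun attack on the silyl alkyne by a wide margin.

**Step 11**
Reactants: 20 diketone
Product: 22 16-endo-hydroxy-7-ketone (aldol; OH anti to the oxygen bridge), via lithium enolate 21 (not isolated)
Conditions: LiN(SiMe3)2, THF, −78 °C; i-Bu2AlH, −78 to −40 °C; AcOH, −78 °C
Reagents that add atoms: none
Why: Only C7 can enolise (C16 lies between quaternary C8 and C13), so masking it as its enolate, a known protection tactic for selective ketone reduction, leaves the strained C16 carbonyl as the sole hydride acceptor; attack is expected from the exo face, and the new centre is lost in step 12.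

**Step 12**
Reactants: 22 aldol
Product: 24 7-enol acetate aldehyde (7-acetoxy-9α,13-epoxy-15-triisopropylsilyl-labd-7-en-14-yn-16-al), via potassium enolate 23 (not isolated)
Conditions: KN(SiMe3)2, THF, −78 to −30 °C; Ac2O, −78 °C
Reagents that add atoms: acetic anhydride CC(=O)OC(C)=O
Why: The alkoxide-triggered retro-aldol cleavage of C8–C16, driven by release of the bicyclic strain, frees C16 as an aldehyde and gives the C7=C8 enolate regiospecifically in aprotic medium, where acetic anhydride captures it on oxygen because C8 is fully substituted.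

**Step 13**
Reactants: 24 enol acetate aldehyde
Product: 26 8β-acetoxy-9α,13-epoxy-7-oxo-15-triisopropylsilyl-labd-14-yn-16-al, via 7α,8α-epoxy acetate 25 (not isolated)
Conditions: dimethyldioxirane, acetone/CH2Cl2, −20 °C; evaporate; toluene, 110 °C, base-washed glass
Reagents that add atoms: dimethyldioxirane CC1(C)OO1
Why: The dioxirane should take the α face because the axial C10 methyl screens the β face, and the thermal enol ester epoxide rearrangement then moves the 7β-acetoxy group to C8 with inversion, giving the axial 8β-acetate, the 8α-methyl group and the C7 ketone.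

**Step 14**
Reactants: 26 acetoxy keto aldehyde
Product: 27 8β-acetoxy-9α,13-epoxy-16-hydroxy-15-triisopropylsilyl-labd-14-yn-7-one
Conditions: NaBH4, MeOH/CH2Cl2, −78 °C
Reagents that add atoms: none
Why: Chemoselective borohydride reduction takes the α-alkoxy aldehyde well before the C7 ketone, which is shielded by quaternary C8, and does not touch the tertiary acetate.

**Step 15**
Reactants: 27 silyl alkynol
Product: 28 (13R)-8β-acetoxy-9α,13-epoxy-16-hydroxylabd-14-yn-7-one
Conditions: Bu4NF, AcOH, THF, 23 °C
Reagents that add atoms: none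
Why: Buffered fluoride protodesilylation frees the terminal alkyne without base-induced loss or migration of the acetate.

**Step 16**
Reactants: 28 alkynol
Product: 29 (13R)-8β-acetoxy-9α,13;15,16-diepoxylabd-14-en-7-one (target, CNP0165143.1)
Conditions: Mo(CO)6 (25 mol %), Et3N, Et2O, hν (350 nm); then 28 in the dark, 23 °C
Reagents that add atoms: none
Why: The molybdenum-catalysed cycloisomerisation of a but-3-yn-1-ol proceeds through a metal vinylidene, so the C16 hydroxyl adds to terminal C15 (5-endo) to give the 2,3-dihydrofuran of ring D, helped by the quaternary C13 and kept safe by the amine medium.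

**Compound list**
1 | 2-bromofuran | Brc1ccco1 | starting material
2 | ethynyltriisopropylsilane | C#C[Si](C(C)C)(C(C)C)C(C)C | starting material
3 | 2-[(triisopropylsilyl)ethynyl]furan | CC(C)[Si](C#Cc1ccco1)(C(C)C)C(C)C | intermediate
4 | 3-methylcyclohex-2-en-1-one | CC1=CC(=O)CCC1 | starting material
5 | allyl chloroformate | C=CCOC(=O)Cl | starting material
6 | 5-lithio-2-[(triisopropylsilyl)ethynyl]furan | [Li]c1ccc(C#C[Si](C(C)C)(C(C)C)C(C)C)o1 | intermediate
7 | dimethyl{5-[(triisopropylsilyl)ethynyl]furan-2-yl}aluminium | C[Al](C)c1ccc(C#C[Si](C(C)C)(C(C)C)C(C)C)o1 | intermediate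
8 | dimethylaluminium enolate (C4=C5, 10S) | C[Al](C)OC1=C[C@@](C)(c2ccc(C#C[Si](C(C)C)(C(C)C)C(C)C)o2)CCC1 | intermediate
9 | allyl (S)-enol carbonate | C=CCOC(=O)OC1=C[C@@](C)(c2ccc(C#C[Si](C(C)C)(C(C)C)C(C)C)o2)CCC1 | intermediate
10 | (2R,3S)-2-allyl-3-methyl-3-furylcyclohexanone | C=CC[C@H]1C(=O)CCC[C@]1(C)c1ccc(C#C[Si](C(C)C)(C(C)C)C(C)C)o1 | intermediate
11 | (1S,2S)-2-allyl-1,3,3-trimethylcyclohexyl furan | C=CC[C@H]1C(C)(C)CCC[C@]1(C)c1ccc(C#C[Si](C(C)C)(C(C)C)C(C)C)o1 | intermediate
12 | vicinal diol from 11 (carbinol epimers) | OCC(O)C[C@H]1C(C)(C)CCC[C@]1(C)c1ccc(C#C[Si](C(C)C)(C(C)C)C(C)C)o1 | intermediate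
13 | C6–C7 aldehyde | O=CC[C@H]1C(C)(C)CCC[C@]1(C)c1ccc(C#C[Si](C(C)C)(C(C)C)C(C)C)o1 | intermediate
14 | 1-bromobut-2-yne | CC#CCBr | starting material
15 | but-2-ynylindium dibromide | CC#CC[In](Br)Br | intermediate
16 | allenyl carbinol (C7 epimers) | C=C=C(C)C(O)C[C@H]1C(C)(C)CCC[C@]1(C)c1ccc(C#C[Si](C(C)C)(C(C)C)C(C)C)o1 | intermediate
17 | allenyl ketone (cycloaddition precursor) | C=C=C(C)C(=O)C[C@H]1C(C)(C)CCC[C@]1(C)c1ccc(C#C[Si](C(C)C)(C(C)C)C(C)C)o1 | intermediate
18 | 7-oxanorbornene adduct | C=C1[C@]2(C#C[Si](C(C)C)(C(C)C)C(C)C)C=C[C@@]3(O2)[C@@]1(C)C(=O)C[C@H]1C(C)(C)CCC[C@@]13C | intermediate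
19 | 11,12-dihydro adduct | C=C1[C@]2(C#C[Si](C(C)C)(C(C)C)C(C)C)CC[C@@]3(O2)[C@@]1(C)C(=O)C[C@H]1C(C)(C)CCC[C@@]13C | intermediate
20 | 7,16-diketone | O=C1[C@]2(C#C[Si](C(C)C)(C(C)C)C(C)C)CC[C@@]3(O2)[C@@]1(C)C(=O)C[C@H]1C(C)(C)CCC[C@@]13C | intermediate
21 | lithium C6=C7 enolate of 20 | O=C1[C@]2(C#C[Si](C(C)C)(C(C)C)C(C)C)CC[C@@]3(O2)[C@@]1(C)C(O[Li])=C[C@H]1C(C)(C)CCC[C@@]13C | intermediate
22 | 16-endo-hydroxy-7-ketone (aldol) | O[C@@H]1[C@]2(C#C[Si](C(C)C)(C(C)C)C(C)C)CC[C@@]3(O2)[C@@]1(C)C(=O)C[C@H]1C(C)(C)CCC[C@@]13C | intermediate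
23 | potassium C7=C8 enolate aldehyde | [K]OC1=C(C)[C@]2(CC[C@](C=O)(C#C[Si](C(C)C)(C(C)C)C(C)C)O2)[C@@]3(C)CCCC(C)(C)[C@@H]3C1 | intermediate
24 | 7-enol acetate aldehyde | CC(=O)OC1=C(C)[C@]2(CC[C@](C=O)(C#C[Si](C(C)C)(C(C)C)C(C)C)O2)[C@@]3(C)CCCC(C)(C)[C@@H]3C1 | intermediate
25 | 7β-acetoxy-7α,8α-epoxide | CC(=O)O[C@@]12C[C@H]3C(C)(C)CCC[C@]3(C)[C@@]4(CC[C@](C=O)(C#C[Si](C(C)C)(C(C)C)C(C)C)O4)[C@]1(C)O2 | intermediate
26 | 8β-acetoxy-7-keto-16-aldehyde | CC(=O)O[C@@]1(C)C(=O)C[C@H]2C(C)(C)CCC[C@]2(C)[C@@]12CC[C@](C=O)(C#C[Si](C(C)C)(C(C)C)C(C)C)O2 | intermediate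
27 | 8β-acetoxy-16-hydroxy-7-ketone, silyl alkyne | CC(=O)O[C@@]1(C)C(=O)C[C@H]2C(C)(C)CCC[C@]2(C)[C@@]12CC[C@](CO)(C#C[Si](C(C)C)(C(C)C)C(C)C)O2 | intermediate
28 | 8β-acetoxy-16-hydroxy-7-ketone, terminal alkyne | CC(=O)O[C@@]1(C)C(=O)C[C@H]2C(C)(C)CCC[C@]2(C)[C@@]12CC[C@](CO)(C#C)O2 | intermediate
29 | 8β-acetoxy-9α,13;15,16-diepoxylabd-14-en-7-one | CC(=O)O[C@@]1(C)C(=O)C[C@H]2C(C)(C)CCC[C@]2(C)[C@@]12CC[C@]1(C=COC1)O2 | target

Total step count: 16. Longest linear sequence: 16 steps (1 to 29); all other building blocks are purchased.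

**Steps most likely to fail**

1. **Step 8.** The cycloaddition may stall or revert. Two fully substituted carbons form at once, and the endo methyl on C8 is pressed against the axial C10 methyl. Prolonged contact with the Lewis acid may also open the oxygen bridge.
 The fallback sets out from 13 and returns at 20; it moves the C8 methyl group to after the ring closure. Indium-mediated addition of propargyl bromide to 13 gives homopropargylic alcohol F1. Dess–Martin oxidation followed by triethylamine in the same flask gives the unsubstituted allenyl ketone F2, whose C8 carries only hydrogen. Me2AlCl then closes the less crowded 8-demethyl adduct F3, diimide gives its dihydro derivative F4, and ozonolysis gives the enolisable 8-demethyl diketone F5. C-methylation (K2CO3, MeI, acetone) on the endo face, with ring B holding C7 exo, leads to 20. The C8 configuration is erased in step 12 in any case.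

2. **Step 12.** The potassium enolate may expel the axial C9–O bond (β-elimination that opens ring C) before it is acetylated. Cleavage may also be slow, because in the chair form of ring B the C8–C16 bond lies close to the carbonyl plane.
 The fallback sets out from 22 and returns at 24; it avoids a stoichiometric metal enolate. K2CO3 in methanol effects the retro-aldol under protic conditions, so the enolate is protonated at once and keto aldehyde F6 results. Soft enolisation (Me3SiOTf, Et3N) towards the more substituted side gives trimethylsilyl enol ether F7; the aldehyde cannot enolise. Acetyl fluoride with catalytic Bu4NF then exchanges silicon for acetyl on oxygen to give 24.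

3. **Step 13.** Facial selectivity of the epoxidation may be poor or reversed, because the α face carries the pseudoaxial ring C oxygen and the nearby formyl group. Traces of acid may also divert the α-epoxide into the retentive pathway.
 The fallback sets out from 24 and returns at 26. If the oxidant takes the β face, the 7β,8β-epoxy acetate F8 is treated with catalytic p-toluenesulfonic acid in CH2Cl2. This opens the epoxide at the acetal carbon C7 and hands the acetyl group to the C8 oxygen with retention, so both epoxides lead to the same 8β-acetate 26.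

**Further compounds**
F1 | step 8 | homopropargylic alcohol (carbinol epimers) | C#CCC(O)C[C@H]1C(C)(C)CCC[C@]1(C)c1ccc(C#C[Si](C(C)C)(C(C)C)C(C)C)o1
F2 | step 8 | unsubstituted allenyl ketone | C=C=CC(=O)C[C@H]1C(C)(C)CCC[C@]1(C)c1ccc(C#C[Si](C(C)C)(C(C)C)C(C)C)o1
F3 | step 8 | 8-demethyl oxanorbornene adduct | C=C1[C@]2(C#C[Si](C(C)C)(C(C)C)C(C)C)C=C[C@@]3(O2)[C@H]1C(=O)C[C@H]1C(C)(C)CCC[C@@]13C
F4 | step 8 | 8-demethyl dihydro adduct | C=C1[C@]2(C#C[Si](C(C)C)(C(C)C)C(C)C)CC[C@@]3(O2)[C@H]1C(=O)C[C@H]1C(C)(C)CCC[C@@]13C
F5 | step 8 | 8-demethyl 7,16-diketone | O=C1[C@]2(C#C[Si](C(C)C)(C(C)C)C(C)C)CC[C@@]3(O2)[C@H]1C(=O)C[C@H]1C(C)(C)CCC[C@@]13C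
F6 | step 12 | keto aldehyde (8α-methyl, H-8β) | C[C@@H]1C(=O)C[C@H]2C(C)(C)CCC[C@]2(C)[C@@]12CC[C@](C=O)(C#C[Si](C(C)C)(C(C)C)C(C)C)O2
F7 | step 12 | trimethylsilyl 7-enol ether aldehyde | C[Si](C)(C)OC1=C(C)[C@]2(CC[C@](C=O)(C#C[Si](C(C)C)(C(C)C)C(C)C)O2)[C@@]3(C)CCCC(C)(C)[C@@H]3C1
F8 | step 13 | 7α-acetoxy-7β,8β-epoxide | CC(=O)O[C@]12C[C@H]3C(C)(C)CCC[C@]3(C)[C@@]4(CC[C@](C=O)(C#C[Si](C(C)C)(C(C)C)C(C)C)O4)[C@@]1(C)O2
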